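Readings and results are calculated with made-up constants, noise included.

A single molecule of starting material cannot be followed through a flask, but its chances at a fork can be read from many molecules. Here the fork is where a molecule stands late in the run: as starting material, target or isomer of the product A.

common to all: starting material 0.15 M (fed, over 15 s)
- Monday's: protic impurity 1.5 mM; free catalyst 5.6 mol%; run made earlier
- Saturday's: protic impurity 6 mM; free catalyst 5.6 mol%; run made earlier
- Friday's: protic impurity 3 mM; free catalyst 11 mol%; run made earlier
- flask: protic impurity 3.00 mM; free catalyst 5.6 mol%; time 10 min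

- Monday's (time / min: starting material / %, target / %, isomer of the product A / %): 0.667: 47.8, 5.6, 43.9; 2.00: 32.3, 6.2, 58.5; 3.00: 31.5, 7.8, 56.1; 5.00: 33.5, 7.0, 58.3; 8.00: 34.7, 5.0, 58.1; 10.0: 32.1, 6.2, 55.0; 12.0: 32.7, 6.3, 58.6
- Saturday's (time / min: starting material / %, target / %, isomer of the product A / %): 1.00: 38.3, 6.5, 48.2; 1.33: 33.1, 5.8, 53.4; 2.00: 32.1, 5.0, 54.8; 3.00: 31.8, 6.0, 55.5; 5.00: 31.3, 5.1, 56.0; 8.00: 30.5, 6.8, 55.6; 12.0: 30.3, 3.9, 54.2
- Friday's (time / min: starting material / %, target / %, isomer of the product A / %): 1.00: 39.2, 8.4, 49.8; 3.00: 33.5, 5.9, 56.9; 6.00: 32.8, 6.6, 55.3; 8.00: 33.2, 4.2, 57.2; 12.0: 32.4, 6.9, 55.6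

(standard deviation of a reading: 1 percentage point)

1. share of the starting material used up at 10 min
2. target at 10 min, in percent of the starting material charged
3. isomer of the product A at 10 min, in percent of the starting material charged

- the earlier runs were read with a standard deviation of 1 percentage point

The tables are read from 3.00 min on, where each run scatters about a level. The isomer's part of the three measured species comes to 59.2 % in Monday's run. With protic impurity raised to 6 mM, Saturday's run reads 60.3 %. With twice the catalyst and 3 mM of protic impurity, Friday's run reads 59.1 %. That is a spread of 1.2 points, against a scatter of 1 point on one reading. Their mean, 59.6 %, is the isomer share: the chance that a molecule found among the three species stands as the isomer.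

Friday's run has the flask's 3.00 mM of impurity, and its three species sum to 95.1 % on average. This reckoning therefore puts the flask's isomer at 56.7 %.

The forecast, seeing “the same plateau within about 3 minutes”, gives conversion 67.5 %, target 6 % and isomer 56.5 %. That isomer figure and this reckoning lie 0.20 points apart.

The flask gives conversion 68.0 %, target 5.92 % and isomer 56.6 %, each inside the forecast's range.

    starting material + free catalyst ⇌ target + free catalyst, rate k1*[starting material]*[free catalyst] forward; the back reaction follows from the equilibrium constant (K = 0.190, k = 0.830 L mol⁻¹ s⁻¹)
    target + free catalyst ⇌ isomer of the product A + free catalyst, rate k2*[free catalyst]*[target] forward; the back reaction follows from the equilibrium constant (K = 9.30, k = 0.680 L mol⁻¹ s⁻¹)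
    isomer of the product A ⇌ starting material (k = 0.0150 s⁻¹)
    2 free catalyst → spent catalyst (k = 0.760 L mol⁻¹ s⁻¹)
    target + free catalyst ⇌ isomer of the product B + free catalyst, rate k5*[free catalyst]*[target] forward; the back reaction follows from the equilibrium constant (K = 0.650, k = 1.20 L mol⁻¹ s⁻¹)
    starting material + protic impurity → quenched substrate (k = 5.00 L mol⁻¹ s⁻¹)

Free catalyst in the flask fell from 20.7 % of the catalyst charged at 5.00 min to 11.5 % at 10.0 min, while the largest change in the share of a substrate, an intermediate or a product over that time was 0.34 points. The neighbour flask with 14 mol% of free catalyst holds 94.2 % in the three species. The isomer share turns that sum into 56.1 % of isomer of the product A, and that flask holds 56.3 %.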